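**Retrosynthetic overview**
1. Labels used in the text: dienone ring C1 (C=O), C2 (allyl-bearing), C3, C4 (quaternary C–OMe), C5 (C–OMe), C6; side chain C8 (CHMe) and C7 (benzylic CH–O). The C7 acetate comes last, from a MOM-protected alcohol.
2. Key disconnection: ring bond C1–C2 together with the O–CH3 bond at C4. The carbocycle is unravelled to the 5-alkenyl methyl tetronate 15, in which C1, C6, C5, C4 and the C4 oxygen form a 4-methoxyfuran-2(5H)-one ring and C2 is the iodine-bearing carbon of a (Z)-alkenyl iodide.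
3. Enabling feature: the oxygen on C4 is 1,4-related to the carbonyl carbon C1 through C5(OMe)=C6, so the array O–C4–C5(OMe)=C6–C1(=O) is exactly a tetronate ring. That ring holds C4 cis to C1, the Z-iodoalkene holds C2 cis to C4, and acyl transfer from the lactone to C2 releases the ring oxygen as the C4 alkoxide, which is methylated in the same flask.
4. The tetronate comes from the tertiary 4-hydroxy-2-ynoate 13 (methanol addition and lactonisation). C4 is set by chelation-controlled addition of methyl lithiopropiolate to the (Z)-β-iodoenone 10. Compound 10 comes from ynone 9 (NaI/AcOH), which comes from a Weinreb amide and pent-1-en-4-yne. C7 and C8 come from an Evans syn aldol with veratraldehyde.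
5. Ring order: the veratryl ring is bought; the furanone ring is formed in step 7; the cyclohexadienone ring is formed in step 8 at the expense of the furanone ring.

Key step: step 8

Remark: pent-1-en-4-yne and methyl propiolate are taken as purchasable building blocks.

**Step 1**
Reactants: 1 (4R)-4-benzyl-3-propanoyl-1,3-oxazolidin-2-one; 2 3,4-dimethoxybenzaldehyde
Product: 4 (4R)-4-benzyl-3-[(2R,3R)-3-(3,4-dimethoxyphenyl)-3-hydroxy-2-methylpropanoyl]-1,3-oxazolidin-2-one, via dibutylboron Z-enolate 3 (not isolated)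
Conditions: Bu2BOTf, i-Pr2NEt, CH2Cl2, 0 °C; then 2, −78 → 0 °C; H2O2, MeOH, pH 7 buffer
Reagents that add atoms: none
Why: Evans syn aldol reaction; the Z-boron enolate reacts through a Zimmerman–Traxler chair in which the benzyl group of the auxiliary shields one enolate face, which should set C7 and C8 together as the (2R,3R) syn pair.

**Step 2**
Reactants: 4 aldol adduct
Product: 5 (2R,3R)-3-(3,4-dimethoxyphenyl)-3-hydroxy-N-methoxy-N,2-dimethylpropanamide
Conditions: MeNHOMe·HCl, AlMe3, CH2Cl2, −20 → 0 °C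
Reagents that add atoms: N,O-dimethylhydroxylamine hydrochloride CNOC.Cl
Why: Weinreb transamidation of the imide with the aluminium amide made in the flask; the free β-hydroxyl directs attack to the exocyclic carbonyl and the α-centre should not epimerise.

**Step 3**
Reactants: 5 hydroxy Weinreb amide
Product: 6 (2R,3R)-3-(3,4-dimethoxyphenyl)-N-methoxy-3-(methoxymethoxy)-N,2-dimethylpropanamide
Conditions: MOMCl, i-Pr2NEt, Bu4NI (cat.), CH2Cl2, 0 → 40 °C
Reagents that add atoms: chloromethyl methyl ether COCCl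
Why: O-alkylation of the secondary alcohol as its methoxymethyl ether, a group that chelates in step 6 and withstands acetylides, NaI/AcOH, methoxide and t-BuLi.

**Step 4**
Reactants: 6 MOM-protected Weinreb amide; 7 pent-1-en-4-yne
Product: 9 (1R,2R)-1-(3,4-dimethoxyphenyl)-1-(methoxymethoxy)-2-methyloct-7-en-4-yn-3-one, via lithium pent-4-en-1-yn-1-ide 8 (not isolated)
Conditions: 7, n-BuLi, THF, −78 °C; then 6, −78 → −20 °C; cold 1 M HCl quench
Reagents that add atoms: none
Why: Weinreb ketone synthesis; the chelated tetrahedral adduct survives until the cold acid quench, so neither over-addition nor epimerisation at C8 is expected, and the quench removes the liberated amine before it can add to the ynone.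

**Step 5**
Reactants: 9 ynone
Product: 10 (1R,2R,4Z)-1-(3,4-dimethoxyphenyl)-5-iodo-1-(methoxymethoxy)-2-methylocta-4,7-dien-3-one
Conditions: NaI, AcOH, 23 °C
Reagents that add atoms: sodium iodide [Na+].[I-]
Why: conjugate hydroiodination of an ynone; iodide adds at the β-carbon (C2) and protonation occurs anti, which should give the kinetic Z-β-iodoenone with iodine cis to the C4 carbonyl, while the unactivated terminal alkene is left alone.

**Step 6**
Reactants: 10 (Z)-β-iodoenone; 11 methyl propiolate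
Product: 13 methyl (4S,5Z)-4-[(1R,2R)-1-(3,4-dimethoxyphenyl)-1-(methoxymethoxy)propan-2-yl]-4-hydroxy-6-iodonona-5,8-dien-2-ynoate, via methyl 3-lithiopropiolate 12 (not isolated)
Conditions: 11, LiN(SiMe3)2, Et2O, −78 °C; then 10 precomplexed with MgBr2·OEt2 in CH2Cl2–Et2O, −78 °C; AcOH quench at −78 °C
Reagents that add atoms: none
Why: 1,2-addition of an alkynyl nucleophile to the ketone under Cram–Reetz 1,3-chelation control; MgBr2 bridges the ketone oxygen and the MOM ether oxygen in a six-membered chelate on which the C8 methyl and the C7 aryl group are cis (syn-aldol origin), so the acetylide should enter from the opposite face and set C4 with its oxygen syn to both the C8 methyl and the C7 oxygen (4S in 13, the configuration of the target), and the hard, weakly basic acetylide should attack the carbonyl and not the iodine-bearing β-carbon.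

**Step 7**
Reactants: 13 tertiary 4-hydroxy-2-ynoate
Product: 15 (5S)-5-[(1R,2R)-1-(3,4-dimethoxyphenyl)-1-(methoxymethoxy)propan-2-yl]-5-[(1Z)-2-iodopenta-1,4-dien-1-yl]-4-methoxyfuran-2(5H)-one, via open E-methoxyenoate 14 (not isolated)
Conditions: NaOMe (0.3 equiv), MeOH, 0 → 23 °C
Reagents that add atoms: methanol CO
Why: tetronate synthesis from a 4-hydroxy-2-ynoate; methoxide adds reversibly at the β-carbon (C5) and the enoate isomer with the carbinol cis to the ester lactonises, which installs the C5 methoxy group and locks C4 cis to C1 without touching the C4 stereocentre.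

**Step 8**
Reactants: 15 iodoalkenyl tetronate
Product: 19 (4R)-4-[(1R,2R)-1-(3,4-dimethoxyphenyl)-1-(methoxymethoxy)propan-2-yl]-4,5-dimethoxy-2-(prop-2-en-1-yl)cyclohexa-2,5-dien-1-one, via alkenyllithium 16 (not isolated), via bridged lithium hemiketalate 17 (not isolated), via lithium 4-oxidodienone 18 (not isolated)
Conditions: t-BuLi (2.1 equiv), THF–Et2O, high dilution, −100 → −20 °C; then MeOTf, −78 → 0 °C
Reagents that add atoms: methyl trifluoromethanesulfonate COS(=O)(=O)C(F)(F)F
Why: Proposed new method: iodine–lithium exchange, which at −100 °C should outrun attack of t-BuLi on the deactivated vinylogous-carbonate carbonyl, gives alkenyllithium 16 with retention of the Z geometry; its carbanionic C2 lies over the lactone carbonyl C1 and adds to it across the five-membered ring to give the 1-oxido-7-oxabicyclo[2.2.1]heptadiene 17, which collapses by cleavage of the C1–O bridge bond (strain release, formation of the vinylogous-ester carbonyl) to the 4-oxidocyclohexadienone 18, and MeOTf then caps the tertiary alkoxide as the C4 methyl ether. The closest known reaction types are the Parham-type cycloacylation of carbanions from halogen–lithium exchange on tethered esters, and the spontaneous opening of 1-alkoxy-7-oxanorbornadienes (2-alkoxyfuran–alkyne adducts) to 4-oxycyclohexadienones and phenols, which indicates that the bridged species lies on a downhill path; what is new is reaching it by transannular anionic attack on a tetronate. The six-membered carbocycle closes by a 6-exo-trig acyl addition (carbonyl oxygen exocyclic to the new ring), after which the five-membered lactone ring is opened. No stereocentre is made or touched in the product: the C4–O, C4–C8 and C4–C5 bonds stay intact, so C4 keeps the configuration set in step 6, and the transient C1 centre of 17 is dictated by the bridge. The step needs attack of C2 on C1 in preference to proton transfer or bimolecular addition; the Z-iodoalkene from step 5 and the lactone ring from step 7 place C2 and C1 on the same side of C4, the 5,5-disubstitution removes the acidic γ-hydrogen of the tetronate, and high dilution disfavours intermolecular paths.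

**Step 9**
Reactants: 19 MOM-protected dienone
Product: 20 (4R)-4-[(1R,2R)-1-(3,4-dimethoxyphenyl)-1-hydroxypropan-2-yl]-4,5-dimethoxy-2-(prop-2-en-1-yl)cyclohexa-2,5-dien-1-one
Conditions: TMSOTf, 2,2'-bipyridyl, CH2Cl2, 0 °C; then H2O
Reagents that add atoms: none
Why: mild non-protic cleavage of a methoxymethyl acetal through an N-(alkoxymethyl)pyridinium salt that water hydrolyses, chosen because protic acid would endanger the electron-rich benzylic C7–O bond and the dienone, and because methyl ethers and the enol ether are inert to it.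

**Step 10**
Reactants: 20 hydroxy dienone
Product: 21 (1R,2R)-1-(3,4-dimethoxyphenyl)-2-[(1R)-1,2-dimethoxy-4-oxo-5-(prop-2-en-1-yl)cyclohexa-2,5-dien-1-yl]propyl acetate (CNP0159267.1)
Conditions: Ac2O, pyridine, DMAP (cat.), CH2Cl2, 0 → 23 °C
Reagents that add atoms: acetic anhydride CC(=O)OC(C)=O
Why: DMAP-catalysed acetylation of the only hydroxyl group, a secondary benzylic alcohol; no stereocentre is involved.

**Compound list**
1 | (4R)-4-benzyl-3-propanoyl-1,3-oxazolidin-2-one | CCC(=O)N1[C@H](Cc2ccccc2)COC1=O | starting material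
2 | 3,4-dimethoxybenzaldehyde | COc1ccc(C=O)cc1OC | starting material
3 | dibutylboron (Z)-enolate of 1 | CCCCB(CCCC)O/C(=C\C)N1[C@H](Cc2ccccc2)COC1=O | intermediate
4 | (4R)-4-benzyl-3-[(2R,3R)-3-(3,4-dimethoxyphenyl)-3-hydroxy-2-methylpropanoyl]-1,3-oxazolidin-2-one | O=C1OC[C@@H](Cc2ccccc2)N1C(=O)[C@H](C)[C@@H](O)c1ccc(OC)c(OC)c1 | intermediate
5 | (2R,3R)-3-(3,4-dimethoxyphenyl)-3-hydroxy-N-methoxy-N,2-dimethylpropanamide | CON(C)C(=O)[C@H](C)[C@@H](O)c1ccc(OC)c(OC)c1 | intermediate
6 | (2R,3R)-3-(3,4-dimethoxyphenyl)-N-methoxy-3-(methoxymethoxy)-N,2-dimethylpropanamide | CON(C)C(=O)[C@H](C)[C@@H](OCOC)c1ccc(OC)c(OC)c1 | intermediate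
7 | pent-1-en-4-yne | C=CCC#C | starting material
8 | lithium pent-4-en-1-yn-1-ide | [Li]C#CCC=C | intermediate
9 | (1R,2R)-1-(3,4-dimethoxyphenyl)-1-(methoxymethoxy)-2-methyloct-7-en-4-yn-3-one | C=CCC#CC(=O)[C@H](C)[C@@H](OCOC)c1ccc(OC)c(OC)c1 | intermediate
10 | (1R,2R,4Z)-1-(3,4-dimethoxyphenyl)-5-iodo-1-(methoxymethoxy)-2-methylocta-4,7-dien-3-one | C=CC/C(I)=C/C(=O)[C@H](C)[C@@H](OCOC)c1ccc(OC)c(OC)c1 | intermediate
11 | methyl propiolate | C#CC(=O)OC | starting material
12 | methyl 3-lithiopropiolate | [Li]C#CC(=O)OC | intermediate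
13 | methyl (4S,5Z)-4-[(1R,2R)-1-(3,4-dimethoxyphenyl)-1-(methoxymethoxy)propan-2-yl]-4-hydroxy-6-iodonona-5,8-dien-2-ynoate | C=CC/C(I)=C/[C@@](O)([C@H](C)[C@@H](OCOC)c1ccc(OC)c(OC)c1)C#CC(=O)OC | intermediate
14 | methyl (2E,4S,5Z)-4-[(1R,2R)-1-(3,4-dimethoxyphenyl)-1-(methoxymethoxy)propan-2-yl]-4-hydroxy-6-iodo-3-methoxynona-2,5,8-trienoate | C=CC/C(I)=C/[C@@](O)([C@H](C)[C@@H](OCOC)c1ccc(OC)c(OC)c1)/C(OC)=C\C(=O)OC | intermediate
15 | (5S)-5-[(1R,2R)-1-(3,4-dimethoxyphenyl)-1-(methoxymethoxy)propan-2-yl]-5-[(1Z)-2-iodopenta-1,4-dien-1-yl]-4-methoxyfuran-2(5H)-one | C=CC/C(I)=C/[C@@]1(OC(=O)C=C1OC)[C@H](C)[C@@H](OCOC)c1ccc(OC)c(OC)c1 | intermediate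
16 | alkenyllithium from 15 (iodine replaced by lithium, alkene geometry retained) | C=CC/C([Li])=C/[C@@]1(OC(=O)C=C1OC)[C@H](C)[C@@H](OCOC)c1ccc(OC)c(OC)c1 | intermediate
17 | lithium 4-[(1R,2R)-1-(3,4-dimethoxyphenyl)-1-(methoxymethoxy)propan-2-yl]-5-methoxy-2-(prop-2-en-1-yl)-7-oxabicyclo[2.2.1]hepta-2,5-dien-1-olate | C=CCC1=C[C@@]2(O[C@@]1([O-])C=C2OC)[C@H](C)[C@@H](OCOC)c1ccc(OC)c(OC)c1.[Li+] | intermediate
18 | lithium (1R)-1-[(1R,2R)-1-(3,4-dimethoxyphenyl)-1-(methoxymethoxy)propan-2-yl]-2-methoxy-4-oxo-5-(prop-2-en-1-yl)cyclohexa-2,5-dien-1-olate | C=CCC1=C[C@@]([O-])([C@H](C)[C@@H](OCOC)c2ccc(OC)c(OC)c2)C(OC)=CC1=O.[Li+] | intermediate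
19 | (4R)-4-[(1R,2R)-1-(3,4-dimethoxyphenyl)-1-(methoxymethoxy)propan-2-yl]-4,5-dimethoxy-2-(prop-2-en-1-yl)cyclohexa-2,5-dien-1-one | C=CCC1=C[C@@](OC)([C@H](C)[C@@H](OCOC)c2ccc(OC)c(OC)c2)C(OC)=CC1=O | intermediate
20 | (4R)-4-[(1R,2R)-1-(3,4-dimethoxyphenyl)-1-hydroxypropan-2-yl]-4,5-dimethoxy-2-(prop-2-en-1-yl)cyclohexa-2,5-dien-1-one | C=CCC1=C[C@@](OC)([C@H](C)[C@@H](O)c2ccc(OC)c(OC)c2)C(OC)=CC1=O | intermediate
21 | (1R,2R)-1-(3,4-dimethoxyphenyl)-2-[(1R)-1,2-dimethoxy-4-oxo-5-(prop-2-en-1-yl)cyclohexa-2,5-dien-1-yl]propyl acetate | C=CCC1=C[C@@](OC)([C@H](C)[C@@H](OC(C)=O)c2ccc(OC)c(OC)c2)C(OC)=CC1=O | target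

**Step count and risks**
Total step count: 10. Longest linear sequence: 10 steps (from 1).

Steps most likely to fail:

1. Step 8 (proposed new method). The transannular acyl transfer may be slower than quenching of the alkenyllithium by proton transfer, than its isomerisation to a pentadienyl anion, or than bimolecular addition; the hindered alkoxide may also be methylated incompletely. The fallback uses known chemistry, sets out from 15 and comes back at 19. DIBAL-H (CH2Cl2, −78 °C) should reduce the lactone to the 2,5-dihydrofuran-2-ol (lactol, anomeric mixture) F1, which cannot aromatise because C4 is quaternary. CrCl2 with NiCl2 (cat.) in DMSO–THF should then close the same C1–C2 bond by intramolecular Nozaki–Hiyama–Kishi addition of the alkenyl iodide to the open hydroxy-enal form, giving the cyclohexa-2,5-diene-1,4-diol F2. MnO2 (CH2Cl2) should oxidise its doubly allylic secondary alcohol to the 4-hydroxycyclohexadienone F3, and MeI/Ag2O should methylate the tertiary hydroxyl to give 19.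

2. Step 6. Addition–elimination at the iodine-bearing β-carbon, γ-deprotonation of the skipped dienone, or erosion of the Z-iodide may compete with carbonyl addition. The fallback sets out from 9 and comes back at 15. Methyl 3-lithiopropiolate 12 is added to ynone 9 under the same MgBr2 chelation, which should give the bis-alkynyl carbinol F4 with the same facial preference. NaOMe/MeOH should convert it into the alkynyl tetronate F5. Trans-hydrosilylation with Et3SiH and [Cp*Ru(MeCN)3]PF6 (cat.) in CH2Cl2 should place silicon on the alkyne carbon remote from the quaternary centre, giving the (Z)-alkenylsilane F6. Iododesilylation with N-iodosuccinimide in (CF3)2CHOH at 0 °C, with retention of geometry, should then give 15.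

3. Step 9. During acetal cleavage the silyl Lewis acid may trigger ionisation at the electron-rich benzylic C7–O bond or a dienone–phenol shift, and the liberated C7 hydroxyl may add in conjugate fashion to the dienone. The fallback moves the protecting-group change ahead of the ring closure; it sets out from 15 and comes back at 20. The MOM group is removed from the robust tetronate (TMSOTf, 2,2'-bipyridyl; H2O) to give the hydroxy tetronate F7. TESOTf/2,6-lutidine should give the triethylsilyl ether F8, and the conditions of step 8 should convert it into the silyl-protected dienone F9. Buffered HF·pyridine (THF–pyridine, 0 °C) should then release 20 under nearly neutral conditions.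

**Further compounds**
F1 | step 8 | (5S)-5-[(1R,2R)-1-(3,4-dimethoxyphenyl)-1-(methoxymethoxy)propan-2-yl]-5-[(1Z)-2-iodopenta-1,4-dien-1-yl]-4-methoxy-2,5-dihydrofuran-2-ol (anomeric mixture) | C=CC/C(I)=C/[C@@]1(OC(O)C=C1OC)[C@H](C)[C@@H](OCOC)c1ccc(OC)c(OC)c1
F2 | step 8 | (4R)-4-[(1R,2R)-1-(3,4-dimethoxyphenyl)-1-(methoxymethoxy)propan-2-yl]-5-methoxy-2-(prop-2-en-1-yl)cyclohexa-2,5-diene-1,4-diol (mixture at C1) | C=CCC1=C[C@@](O)([C@H](C)[C@@H](OCOC)c2ccc(OC)c(OC)c2)C(OC)=CC1O
F3 | step 8 | (4R)-4-[(1R,2R)-1-(3,4-dimethoxyphenyl)-1-(methoxymethoxy)propan-2-yl]-4-hydroxy-5-methoxy-2-(prop-2-en-1-yl)cyclohexa-2,5-dien-1-one | C=CCC1=C[C@@](O)([C@H](C)[C@@H](OCOC)c2ccc(OC)c(OC)c2)C(OC)=CC1=O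
F4 | step 6 | methyl (4S)-4-[(1R,2R)-1-(3,4-dimethoxyphenyl)-1-(methoxymethoxy)propan-2-yl]-4-hydroxynon-8-ene-2,5-diynoate | C=CCC#C[C@@](O)([C@H](C)[C@@H](OCOC)c1ccc(OC)c(OC)c1)C#CC(=O)OC
F5 | step 6 | (5S)-5-[(1R,2R)-1-(3,4-dimethoxyphenyl)-1-(methoxymethoxy)propan-2-yl]-4-methoxy-5-(pent-4-en-1-yn-1-yl)furan-2(5H)-one | C=CCC#C[C@@]1(OC(=O)C=C1OC)[C@H](C)[C@@H](OCOC)c1ccc(OC)c(OC)c1
F6 | step 6 | (5S)-5-[(1R,2R)-1-(3,4-dimethoxyphenyl)-1-(methoxymethoxy)propan-2-yl]-4-methoxy-5-[(1Z)-2-(triethylsilyl)penta-1,4-dien-1-yl]furan-2(5H)-one | C=CC/C([Si](CC)(CC)CC)=C/[C@@]1(OC(=O)C=C1OC)[C@H](C)[C@@H](OCOC)c1ccc(OC)c(OC)c1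
F7 | step 9 | (5S)-5-[(1R,2R)-1-(3,4-dimethoxyphenyl)-1-hydroxypropan-2-yl]-5-[(1Z)-2-iodopenta-1,4-dien-1-yl]-4-methoxyfuran-2(5H)-one | C=CC/C(I)=C/[C@@]1(OC(=O)C=C1OC)[C@H](C)[C@@H](O)c1ccc(OC)c(OC)c1
F8 | step 9 | (5S)-5-[(1R,2R)-1-(3,4-dimethoxyphenyl)-1-(triethylsilyloxy)propan-2-yl]-5-[(1Z)-2-iodopenta-1,4-dien-1-yl]-4-methoxyfuran-2(5H)-one | C=CC/C(I)=C/[C@@]1(OC(=O)C=C1OC)[C@H](C)[C@@H](O[Si](CC)(CC)CC)c1ccc(OC)c(OC)c1
F9 | step 9 | (4R)-4-[(1R,2R)-1-(3,4-dimethoxyphenyl)-1-(triethylsilyloxy)propan-2-yl]-4,5-dimethoxy-2-(prop-2-en-1-yl)cyclohexa-2,5-dien-1-one | C=CCC1=C[C@@](OC)([C@H](C)[C@@H](O[Si](CC)(CC)CC)c2ccc(OC)c(OC)c2)C(OC)=CC1=O
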